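3 questions stand on the next flask, and one decision lies behind them: raise [substrate] to 0.67 M and leave [precatalyst] at 67 mM, or pay for Monday's 100 mM.

| flask | substrate | coupling partner | capture agent | precatalyst | remark | time |
|---|---|---|---|---|---|---|
| Tuesday's | 0.34 M | 0.67 M | 0.67 M | 67 mM | run made earlier |  |
| Wednesday's | 0.50 M | 0.67 M | 0.67 M | 67 mM | run made earlier |  |
| Monday's | 0.67 M | 0.67 M | 0.67 M | 100 mM | run made earlier |  |
| flask | 0.67 M | 0.670 M | 0.670 M | 67 mM |  | 20 min |

| run | time / min | trapped intermediate / % | product / % |
|---|---|---|---|
| Tuesday's | 0.833 | 24.2 | 27.0 |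
| Tuesday's | 2.50 | 38.5 | 59.6 |
| Tuesday's | 4.00 | 39.0 | 60.3 |
| Tuesday's | 6.00 | 38.9 | 60.8 |
| Tuesday's | 10.0 | 39.9 | 60.2 |
| Tuesday's | 12.0 | 38.7 | 60.8 |
| Wednesday's | 0.833 | 23.4 | 27.0 |
| Wednesday's | 2.50 | 38.3 | 57.9 |
| Wednesday's | 4.00 | 39.3 | 60.8 |
| Wednesday's | 6.00 | 39.1 | 60.5 |
| Wednesday's | 10.0 | 39.5 | 62.0 |
| Wednesday's | 12.0 | 39.0 | 60.3 |
| Monday's | 1.00 | 26.4 | 42.7 |
| Monday's | 2.00 | 33.4 | 59.9 |
| Monday's | 3.00 | 34.6 | 63.8 |
| Monday's | 6.00 | 34.7 | 64.8 |
| Monday's | 12.0 | 35.9 | 65.5 |

(readings scatter by 0.5 percentage points)

1. ratio of trapped intermediate to product at 12 s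
2. ratio of trapped intermediate to product at 2.0 min
3. ratio of trapped intermediate to product at 20 min

- on the list of suspects stand: precatalyst -> catalyst; coupling partner + catalyst + open intermediate -> catalyst + product; substrate + catalyst <-> catalyst + open intermediate; open intermediate + capture agent -> trapped intermediate

Find first the concentration that sets the order. Tuesday and Wednesday differ in [substrate] alone, 0.34 M against 0.50 M, yet at 0.833 min both read 27.0% of product, as much in one as in the other. Treat the percent curves as pseudo-first-order in substrate, so that in these two runs the substrate charge does not move the split. Monday differs from both runs in [precatalyst] and in [substrate]; at 12.0 min Monday reads a ratio of 0.548.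

Now take the plateau split, the ratio of trapped intermediate to product once the readings stop moving, at 67 mM of precatalyst and equal charges of coupling partner and capture agent. Pooling the last readings of Tuesday and Wednesday gives 0.646, higher than Monday's figure. Commit to that for the late question, with a product share of 60.8% of the substrate charged, against Monday's reading of 65.5%. Charge the flask at 67 mM and accept that difference.

The forecast gives 2.7, 0.71 and 0.67. It places the last “slightly above the 0.645 seen in the dilute runs”, so it stands a little higher than my figure.

The flask gives 2.50, 0.684 and 0.654, and all 3 forecast values stand within their margins.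

    precatalyst → catalyst (k = 0.0119 s⁻¹)
    coupling partner + catalyst + open intermediate → catalyst + product (k = 1.10 M⁻² s⁻¹)
    substrate + catalyst ⇌ catalyst + open intermediate (K = 9.32, k = 6.64 M⁻¹ s⁻¹)
    open intermediate + capture agent → trapped intermediate (k = 0.0184 M⁻¹ s⁻¹)

At 20.0 min the flask holds 60.5% of product and 39.5% of trapped intermediate, with 0% of substrate left. The plateau split read from the dilute runs put the product share at 60.8%, with no integration.

Carry the split to the neighbour with 2.7 M of capture agent. Scaling it by the capture charge gives 2.60, or 27.8% of product. The computed neighbour ends higher than that, at 3.16, with 24.0% of product.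

The numbers in the tables are calculated for substances that don't exist, and the scatter is random.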